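## Retrosynthetic overview

1. Target 19 comes from the bicyclic tertiary alcohol 16 by C7–O butanoylation and global desilylation.
2. Ring A is closed last through the C8–C8a bond: a nickel-catalysed cathodic cyclisation of the alkenyl iodide 15 onto its dioxolanone carbonyl (the lactone carbon becomes C8, pivalaldehyde leaves).
3. The C4a–C5 bond of 15 comes from O-alkylation of iodopyranone 11 with chloroketone 6, then an O-to-C shift of the pyrylium ring (the pyranone oxygen becomes the C5 hydroxyl).
4. Chloroketone 6 comes from (S)-lactic acid through the pivalaldehyde dioxolanone 3 and acylation of its enolate (C6–C7 bond, C7 stereocentre set with retention).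
5. Iodopyranone 11 comes from maltol methyl ether 7 by lateral alkylation (C3 side chain) and C5 iodination. Ring order: the pyran ring is bought, ring A is formed last.

Assumption: the stereocentre read from the SMILES is (7S); compounds 14 and 15 are written without a descriptor for the exocyclic C=C because this push–pull double bond isomerises freely and the geometry disappears in step 6.

## Route

Step 1
Reactants: 1 (S)-lactic acid; 2 pivalaldehyde
Product: 3 (2S,5S)-2-tert-butyl-5-methyl-1,3-dioxolan-4-one
Conditions: p-TsOH·H2O (cat.), H2SO4 (cat.), pentane, reflux, Dean–Stark; crystallisation from pentane/Et2O at −78 °C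
Reagents that add atoms: none
Why: Acid-catalysed acetalisation with azeotropic water removal (Seebach dioxolanone formation) keeps the lactic acid stereocentre, which directs the new acetal centre to the cis (2S,5S) isomer that is purified by cold crystallisation.

Step 2
Reactants: 3 (2S,5S)-2-tert-butyl-5-methyl-1,3-dioxolan-4-one; 4 2-chloro-N-methoxy-N-methylacetamide
Product: 6 (2S,5R)-2-tert-butyl-5-(chloroacetyl)-5-methyl-1,3-dioxolan-4-one, via lithium enolate 5 (not isolated)
Conditions: LiN(iPr)2, THF, −78 °C; then 4, −78 to −45 °C; AcOH quench at −78 °C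
Reagents that add atoms: none
Why: Self-regeneration of stereocentres: the planar enolate 5 is acylated anti to the tert-butyl group of the acetal, so the acyl group enters with net retention at the lactate carbon (new quaternary centre, 5R), and the Weinreb amide (Claisen-type C-acylation) holds the ketone as a chelated tetrahedral adduct until the cold quench.

Step 3
Reactants: 7 3-methoxy-2-methyl-4H-pyran-4-one; 8 tert-butyl(2-iodoethoxy)dimethylsilane
Product: 10 2-[3-(tert-butyldimethylsilyloxy)propyl]-3-methoxy-4H-pyran-4-one, via lithium dienolate 9 (not isolated)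
Conditions: LiN(SiMe3)2, THF, −78 °C; then 8, DMPU, −78 to −20 °C
Reagents that add atoms: none
Why: Vinylogous (lateral) deprotonation of the 2-methyl group gives an extended enolate that is C-alkylated at the exocyclic carbon by the primary iodide (SN2), which restores the pyranone.

Step 4
Reactants: 10 2-[3-(tert-butyldimethylsilyloxy)propyl]-3-methoxy-4H-pyran-4-one
Product: 11 2-[3-(tert-butyldimethylsilyloxy)propyl]-5-iodo-3-methoxy-4H-pyran-4-one
Conditions: N-iodosuccinimide, CF3CO2H (10 mol%), MeCN, 0 °C to rt, dark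
Reagents that add atoms: N-iodosuccinimide, O=C1CCC(=O)N1I
Why: Electrophilic iodination of the vinylogous ester occurs at C5, its only free nucleophilic carbon (beta to the ring oxygen, alpha to the carbonyl), and gives the alkenyl iodide handle.

Step 5
Reactants: 6 (2S,5R)-2-tert-butyl-5-(chloroacetyl)-5-methyl-1,3-dioxolan-4-one; 11 2-[3-(tert-butyldimethylsilyloxy)propyl]-5-iodo-3-methoxy-4H-pyran-4-one
Product: 15 (2S,5R)-2-tert-butyl-5-{(tert-butyldimethylsilyloxy)[2-(3-(tert-butyldimethylsilyloxy)propyl)-5-iodo-3-methoxy-4H-pyran-4-ylidene]acetyl}-5-methyl-1,3-dioxolan-4-one, via iodoketone 12 (not isolated), via alkoxypyrylium triflate 13 (not isolated), via hydroxy ketone 14 (not isolated)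
Conditions: NaI, MeCN, rt; then 11, AgOSO2CF3, 0 to 40 °C, dark; then iPr2NEt, 0 °C to rt; then tBuMe2SiOSO2CF3, 0 °C
Reagents that add atoms: tert-butyldimethylsilyl trifluoromethanesulfonate, CC(C)(C)[Si](C)(C)OS(=O)(=O)C(F)(F)F
Why: Proposed new method: the pyranone carbonyl oxygen, the only nucleophilic site of 11, is alkylated by the silver-activated iodoketone 12 to give the 4-alkoxypyrylium 13; the amine removes the proton between the ketone and the ether oxygen, the enolate carbon attacks the ipso carbon through a spiro-oxirane (a Truce–Smiles or [1,2]-Wittig-type O-to-C shift of the pyrylium ring), and oxirane opening plus a proton shift gives the 4-ylidene alpha-hydroxy ketone 14, so the C4a–C5 bond can form only at the former carbonyl carbon and the pyranone oxygen is kept as the C5 hydroxyl, which is then silylated; no stereocentre is formed or touched; the closest known reaction types are the anionic O-to-C migration of electron-poor heteroaryl groups in alpha-aryloxy carbonyl compounds, the Darzens condensation and the Eschenmoser sulfide contraction.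

Step 6
Reactants: 15 (2S,5R)-2-tert-butyl-5-{(tert-butyldimethylsilyloxy)[2-(3-(tert-butyldimethylsilyloxy)propyl)-5-iodo-3-methoxy-4H-pyran-4-ylidene]acetyl}-5-methyl-1,3-dioxolan-4-one
Product: 16 (7S)-5-(tert-butyldimethylsilyloxy)-3-[3-(tert-butyldimethylsilyloxy)propyl]-7-hydroxy-4-methoxy-7-methyl-6H-isochromene-6,8(7H)-dione
Conditions: NiBr2(MeOCH2CH2OMe) (10 mol%), 4,4'-di-tert-butyl-2,2'-bipyridine (12 mol%), LiBr (0.2 M), DMF, undivided cell, Zn anode, Ni-foam cathode, 5 mA, 2.2 F/mol, rt; then aq NH4Cl
Reagents that add atoms: none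
Why: Proposed new method: cathodically generated zerovalent nickel inserts into the C8a–I bond, one-electron reduction gives a nucleophilic monovalent alkenylnickel (or an alkenylzinc after transmetalation) that adds 6-exo to the dioxolanone carbonyl, an acetal-type activated ester further activated by the divalent zinc released at the anode, and collapse of the hemiketal expels the ring oxygen, which loses pivalaldehyde and unveils the C7 alkoxide, so the C8–C8a bond closes ring A in the electrochemical step without touching the quaternary centre; the closest known reaction types are the nickel–bipyridine electroreductive acylation of aryl and alkenyl halides with acid chlorides or anhydrides, nickel-catalysed reductive ketone synthesis from halides and activated esters, and the Parham cyclisation.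

Step 7
Reactants: 16 (7S)-5-(tert-butyldimethylsilyloxy)-3-[3-(tert-butyldimethylsilyloxy)propyl]-7-hydroxy-4-methoxy-7-methyl-6H-isochromene-6,8(7H)-dione; 17 butanoic anhydride
Product: 18 (7S)-5-(tert-butyldimethylsilyloxy)-3-[3-(tert-butyldimethylsilyloxy)propyl]-4-methoxy-7-methyl-6,8-dioxo-7,8-dihydro-6H-isochromen-7-yl butanoate
Conditions: Et3N, DMAP (20 mol%), CH2Cl2, 0 °C to rt
Reagents that add atoms: none
Why: DMAP-catalysed acyl transfer esterifies the tertiary alpha-hydroxy diketone, the usual way of acylating the C7 hydroxyl of azaphilones, and the quaternary centre has no alpha hydrogen and cannot epimerise.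

Step 8
Reactants: 18 (7S)-5-(tert-butyldimethylsilyloxy)-3-[3-(tert-butyldimethylsilyloxy)propyl]-4-methoxy-7-methyl-6,8-dioxo-7,8-dihydro-6H-isochromen-7-yl butanoate
Product: 19 (7S)-5-hydroxy-3-(3-hydroxypropyl)-4-methoxy-7-methyl-6,8-dioxo-7,8-dihydro-6H-isochromen-7-yl butanoate
Conditions: HF·pyridine, pyridine, THF, 0 °C to rt
Reagents that add atoms: none
Why: Fluoride-mediated desilylation cleaves the silyl enol ether and the primary silyl ether in one operation under buffered conditions free of primary amines, which leave the tertiary butanoate and the pyran chromophore intact.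

## Compound list

1 | (S)-lactic acid | C[C@H](O)C(=O)O | starting material
2 | pivalaldehyde | CC(C)(C)C=O | starting material
3 | (2S,5S)-2-tert-butyl-5-methyl-1,3-dioxolan-4-one (cis) | C[C@@H]1O[C@H](C(C)(C)C)OC1=O | intermediate
4 | 2-chloro-N-methoxy-N-methylacetamide | CON(C)C(=O)CCl | starting material
5 | lithium (2S)-2-tert-butyl-5-methyl-1,3-dioxol-4-olate | CC1=C(O[Li])O[C@@H](C(C)(C)C)O1 | intermediate
6 | (2S,5R)-2-tert-butyl-5-(chloroacetyl)-5-methyl-1,3-dioxolan-4-one | C[C@]1(C(=O)CCl)O[C@H](C(C)(C)C)OC1=O | intermediate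
7 | 3-methoxy-2-methyl-4H-pyran-4-one (maltol methyl ether) | CC1=C(OC)C(=O)C=CO1 | starting material
8 | tert-butyl(2-iodoethoxy)dimethylsilane | CC(C)(C)[Si](C)(C)OCCI | starting material
9 | lithium 3-methoxy-2-methylidene-2H-pyran-4-olate | C=C1OC=CC(O[Li])=C1OC | intermediate
10 | 2-[3-(tert-butyldimethylsilyloxy)propyl]-3-methoxy-4H-pyran-4-one | COC1=C(CCCO[Si](C)(C)C(C)(C)C)OC=CC1=O | intermediate
11 | 2-[3-(tert-butyldimethylsilyloxy)propyl]-5-iodo-3-methoxy-4H-pyran-4-one | COC1=C(CCCO[Si](C)(C)C(C)(C)C)OC=C(I)C1=O | intermediate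
12 | (2S,5R)-2-tert-butyl-5-(iodoacetyl)-5-methyl-1,3-dioxolan-4-one | C[C@]1(C(=O)CI)O[C@H](C(C)(C)C)OC1=O | intermediate
13 | 4-{2-[(2S,4R)-2-tert-butyl-4-methyl-5-oxo-1,3-dioxolan-4-yl]-2-oxoethoxy}-2-[3-(tert-butyldimethylsilyloxy)propyl]-5-iodo-3-methoxypyrylium trifluoromethanesulfonate | COc1c(CCCO[Si](C)(C)C(C)(C)C)[o+]cc(I)c1OCC(=O)[C@@]2(C)O[C@H](C(C)(C)C)OC2=O.[O-]S(=O)(=O)C(F)(F)F | intermediate
14 | (2S,5R)-2-tert-butyl-5-{hydroxy[2-(3-(tert-butyldimethylsilyloxy)propyl)-5-iodo-3-methoxy-4H-pyran-4-ylidene]acetyl}-5-methyl-1,3-dioxolan-4-one (exocyclic C=C isomers interconvert) | COC1=C(CCCO[Si](C)(C)C(C)(C)C)OC=C(I)C1=C(O)C(=O)[C@@]2(C)O[C@H](C(C)(C)C)OC2=O | intermediate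
15 | (2S,5R)-2-tert-butyl-5-{(tert-butyldimethylsilyloxy)[2-(3-(tert-butyldimethylsilyloxy)propyl)-5-iodo-3-methoxy-4H-pyran-4-ylidene]acetyl}-5-methyl-1,3-dioxolan-4-one (exocyclic C=C isomers interconvert) | COC1=C(CCCO[Si](C)(C)C(C)(C)C)OC=C(I)C1=C(O[Si](C)(C)C(C)(C)C)C(=O)[C@@]2(C)O[C@H](C(C)(C)C)OC2=O | intermediate
16 | (7S)-5-(tert-butyldimethylsilyloxy)-3-[3-(tert-butyldimethylsilyloxy)propyl]-7-hydroxy-4-methoxy-7-methyl-6H-isochromene-6,8(7H)-dione | O[C@@]1(C)C(=O)C2=COC(CCCO[Si](C)(C)C(C)(C)C)=C(OC)C2=C(O[Si](C)(C)C(C)(C)C)C1=O | intermediate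
17 | butanoic anhydride | CCCC(=O)OC(=O)CCC | starting material
18 | (7S)-5-(tert-butyldimethylsilyloxy)-3-[3-(tert-butyldimethylsilyloxy)propyl]-4-methoxy-7-methyl-6,8-dioxo-7,8-dihydro-6H-isochromen-7-yl butanoate | CCCC(=O)O[C@@]1(C)C(=O)C2=COC(CCCO[Si](C)(C)C(C)(C)C)=C(OC)C2=C(O[Si](C)(C)C(C)(C)C)C1=O | intermediate
19 | (7S)-5-hydroxy-3-(3-hydroxypropyl)-4-methoxy-7-methyl-6,8-dioxo-7,8-dihydro-6H-isochromen-7-yl butanoate (CNP0439446.2) | CCCC(=O)O[C@@]1(C)C(=O)C2=COC(CCCO)=C(OC)C2=C(O)C1=O | target

## Step count and risks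

Total steps: 8. Longest linear sequence: 6 (steps 1, 2, 5, 6, 7, 8 from 1; equally steps 3, 4, 5, 6, 7, 8 from 7).

The three steps most likely to fail:

Step 5 (proposed new O-alkylation and O-to-C shift). The silver-assisted O-alkylation may be slow, and the pyrylium enolate may rest as a spiro-dioxole instead of closing at carbon. The fallback uses known chemistry, sets out from 11 and comes back at 15. Compound 11 is thionated with Lawesson's reagent (toluene, 80 °C) to 2-[3-(tert-butyldimethylsilyloxy)propyl]-5-iodo-3-methoxy-4H-pyran-4-thione F1. S-alkylation of F1 with iodoketone 12 (made from 6 and NaI as in the route) gives the 4-(acylmethylthio)pyrylium iodide F2. F2 is taken with Et3N and PPh3 through an Eschenmoser sulfide contraction to the pyranylidene ketone F3, which carries hydrogen at C5. Epoxidation of the electron-rich exocyclic double bond of F3 with dimethyldioxirane (acetone, −40 °C, Rubottom-type) gives the same spiro-oxirane as in the route; it opens to 14, which is silylated with tBuMe2SiOSO2CF3 and iPr2NEt to 15. Selectivity of the epoxidation over the C3=C4 enol ether is the open point of this detour.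

Step 6 (proposed new nickel-catalysed cathodic ring closure). Protodeiodination or over-reduction of the product chromophore may compete. The fallback uses known chemistry, sets out from 15 and comes back at 16. Iodine–magnesium exchange with iPrMgCl·LiCl (THF, −40 °C) gives the alkenylmagnesium chloride F4. On warming to 0 °C, F4 attacks the dioxolanone carbonyl in a Parham-type cyclisation, pivalaldehyde is lost, and NH4Cl work-up gives 16.

Step 2 (acylation of the hindered enolate with the chloro Weinreb amide). Proton transfer to the enolate or slow addition may lower the yield. The fallback sets out from 3 and comes back at 6. Enolate 5 is added to acetaldehyde (−78 °C, the standard aldol of this enolate, again anti to tert-butyl) to give (2S,5R)-2-tert-butyl-5-(1-hydroxyethyl)-5-methyl-1,3-dioxolan-4-one F5 as a mixture of carbinol epimers. Dess–Martin oxidation gives (2S,5R)-5-acetyl-2-tert-butyl-5-methyl-1,3-dioxolan-4-one F6. Acid-catalysed alpha-chlorination of the methyl ketone (N-chlorosuccinimide, p-TsOH cat., MeCN), which can enolise only towards the methyl group, gives 6.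

## Further compounds

F1 | step 5 | 2-[3-(tert-butyldimethylsilyloxy)propyl]-5-iodo-3-methoxy-4H-pyran-4-thione | COC1=C(CCCO[Si](C)(C)C(C)(C)C)OC=C(I)C1=S
F2 | step 5 | 4-({2-[(2S,4R)-2-tert-butyl-4-methyl-5-oxo-1,3-dioxolan-4-yl]-2-oxoethyl}sulfanyl)-2-[3-(tert-butyldimethylsilyloxy)propyl]-5-iodo-3-methoxypyrylium iodide | COc1c(CCCO[Si](C)(C)C(C)(C)C)[o+]cc(I)c1SCC(=O)[C@@]2(C)O[C@H](C(C)(C)C)OC2=O.[I-]
F3 | step 5 | (2S,5R)-2-tert-butyl-5-{[2-(3-(tert-butyldimethylsilyloxy)propyl)-5-iodo-3-methoxy-4H-pyran-4-ylidene]acetyl}-5-methyl-1,3-dioxolan-4-one | COC1=C(CCCO[Si](C)(C)C(C)(C)C)OC=C(I)C1=CC(=O)[C@@]2(C)O[C@H](C(C)(C)C)OC2=O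
F4 | step 6 | alkenylmagnesium chloride of 15 (chloromagnesium in place of iodine at pyran C5) | COC1=C(CCCO[Si](C)(C)C(C)(C)C)OC=C([Mg]Cl)C1=C(O[Si](C)(C)C(C)(C)C)C(=O)[C@@]2(C)O[C@H](C(C)(C)C)OC2=O
F5 | step 2 | (2S,5R)-2-tert-butyl-5-(1-hydroxyethyl)-5-methyl-1,3-dioxolan-4-one (carbinol epimers) | CC(O)[C@@]1(C)O[C@H](C(C)(C)C)OC1=O
F6 | step 2 | (2S,5R)-5-acetyl-2-tert-butyl-5-methyl-1,3-dioxolan-4-one | CC(=O)[C@@]1(C)O[C@H](C(C)(C)C)OC1=O
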